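**Plan**
Numbering (germacrane): ring C1–C10, ester C14 on C10, methyl C15 on C4, lactone O6–C12(=O)–C11(=C13)–C7, methacrylate on O8, acetate on O9.
Enabling feature: the enoate alkene C1=C10 and the C4–C5 oxirane (a masked ring-trans alkene) lie 1,5 to each other across C2–C3. Two extra bonds, C1–C4 and C5–C10, therefore fold the ten-membered ring into a bicyclo[2.2.0]hexane (ring A: C1–C4; ring B: C1/C10/C5/C4) fused to a cyclohexane (ring C: C5–C10).
Retrosynthetic cuts, in order: the oxirane O; re-closure of C1–C4 and C5–C10; C11=C13; the acyl groups on O8 and O9; O8 and O9 themselves (back to a C8=C9, then a C7=C8 alkene); C7–C11 and O6–C12; last C1–C10 and C4–C5, which leaves 1-methylcyclobutene and methyl 3-oxocyclohex-1-ene-1-carboxylate.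
Forward: ring A is made in one step and ring C is bought. Ring B closes in the photocycloaddition, lactone ring D closes on the rigid tricycle, heat merges A, B and C into the ten-membered ring, and the oxirane comes last.
Stereochemistry: a chiral Lewis acid fixes the temporary centres C1, C4, C5 and C10, and these send hydride to the convex face (C6). C6 relays to C7 through an ester tether, and the lactone plus the convex face set C9 (OsO4) and C8 (hydride). A chair 1,4-diyl sets both alkene geometries, and allylic strain at C6 with peripheral attack sets C4 and C5.

Key step: step 2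

Notation: germacrane locants are kept for all intermediates. In the tricycles the convex face of ring C carries H5 and the C10 ester, and the concave face carries C4 and C1.
Assumption on the target: the SMILES is read as 4R,5R,6S,7S,8R,9R with C2 and C9 cis on C1=C10. This means H6/H7 cis (cis-fused lactone), O8 cis to C11, O9 trans to O8, and C3 and C6 trans on the oxirane. Because hydride must reach C6 from the convex face, the (1R,2R,5S,6R) photoadduct is the one required.
Assumption on step 2: the sense of induction of the oxazaborolidine on enone 3 cannot be predicted with certainty. Whichever antipode of the prolinol-derived catalyst favours that photoadduct is the one used.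

**Step 1**
Reactants: 1 methylenecyclobutane
Product: 2 1-methylcyclobutene
Conditions: Na/Al2O3 (cat.), neat, 25 °C; distillation
Reagents that add atoms: none
Why: Base-catalysed prototropic alkene isomerisation, in which reversible allylic deprotonation carries the exocyclic double bond into the ring, where the trisubstituted alkene is the favoured isomer at equilibrium.

**Step 2**
Reactants: 3 methyl 3-oxocyclohex-1-ene-1-carboxylate; 2 1-methylcyclobutene (excess)
Product: 4 methyl (1R,2R,5S,6R)-5-methyl-7-oxotricyclo[4.4.0.0(2,5)]decane-1-carboxylate (cis-anti-cis photoadduct; ester on C10, methyl on C4, ketone at C6)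
Conditions: hν (366 nm), oxazaborolidine from α,α-bis(3,5-dimethylphenyl)prolinol and 2,4,6-trifluorophenylboronic acid (50 mol %; the catalyst enantiomer that delivers 4), AlBr3 (50 mol %), CH2Cl2, −75 °C
Reagents that add atoms: none
Why: Proposed new method: coordination of the activated oxazaborolidine to the ketone oxygen of 3 moves the π,π* band to the lamp wavelength, the excited complex crosses to the triplet and adds to 2 through a 1,4-diradical; the closest known reaction types are the oxazaborolidine–AlBr3-catalysed intermolecular [2+2] photocycloaddition of 2-cyclohexenones with simple olefins and the uncatalysed enone–cyclobutene photocycloaddition, but a 3-alkoxycarbonyl enone has not been used under the chiral catalyst. The one ring that closes, cyclobutane B (C1–C10–C5–C4), does so in two stages, C10–C1 bond formation and then, after spin inversion, 1,4-diradical recombination between C5 and C4. C1 and C4 are cis because both belong to the small ring of 2, C5 and C10 are cis because a trans six–four junction is strained and C5 stays epimerisable next to the ketone, and rings A and C end anti because 2 approaches with its CH2–CH2 edge turned away from C6–C9. The absolute configuration of all four centres is set by the aryl group of the catalyst, which covers one face of the bound enone. The step needs regioselectivity: the CH end of 2 is attacked first so that the tertiary C4 radical results, and of the two possible diradicals only the one with spin at C5 and C4 can close without joining two fully substituted carbons, the other falling back to 2 and 3.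

**Step 3**
Reactants: 4 photoadduct
Product: 5 methyl (1R,2R,5S,6R)-5-methyl-7-oxotricyclo[4.4.0.0(2,5)]dec-8-ene-1-carboxylate (C7=C8 enone)
Conditions: IBX (2.5 equiv), PhF–DMSO, 70 °C
Reagents that add atoms: none
Why: IBX dehydrogenation of a ketone through its enol; C4 and C10 bear no hydrogen, so C7–C8 is the only α,β pair that can be desaturated, and the temperature stays far below that needed to open the bicyclo[2.2.0]hexane.

**Step 4**
Reactants: 5 enone
Product: 6 methyl (1R,2R,5S,6R,7S)-7-hydroxy-5-methyltricyclo[4.4.0.0(2,5)]dec-8-ene-1-carboxylate (allylic alcohol, O6 on the concave face, cis to C4)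
Conditions: NaBH4, CeCl3·7H2O, MeOH, −78 °C
Reagents that add atoms: none
Why: Luche reduction gives clean 1,2-addition, and hydride enters from the convex face because the concave side of C6 is closed by C4 and its methyl group, which puts O6 cis to C4 and fixes the 6S centre.

**Step 5**
Reactants: 6 allylic alcohol; 7 diethylphosphonoacetic acid
Product: 8 C6 diethylphosphonoacetate of 6
Conditions: DCC, DMAP (cat.), CH2Cl2, 0 °C → rt
Reagents that add atoms: none
Why: Steglich esterification of a hindered secondary alcohol under neutral conditions, with retention at C6 because only the O–H bond reacts.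

**Step 6**
Reactants: 8 allylic phosphonoacetate
Product: 9 7,8-epoxide of 8 (oxirane on the convex face, trans to O6)
Conditions: mCPBA, CH2Cl2, 0 °C → rt
Reagents that add atoms: mCPBA, O=C(OO)c1cccc(Cl)c1
Why: Prilezhaev epoxidation of the only alkene; the peracid arrives on the convex face, which is also the face opposite the bulky allylic ester, so the oxirane lies trans to O6.

**Step 7**
Reactants: 9 epoxy phosphonoacetate
Product: 10 cis-fused 6,12-lactone with P(O)(OEt)2 on C11 (both C11 epimers) and a convex-face C8 hydroxyl
Conditions: DBU, LiOTf, MeCN, 50 °C
Reagents that add atoms: none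
Why: Intramolecular alkylation of a phosphonate-stabilised carbanion by an epoxide (5-exo-tet, trans-diaxial opening); the tether on O6 reaches only the rear side of the C7–O bond, so C7–C11 forms with inversion and cis to O6 (7S in the target), while the protonated amine quenches the C8 alkoxide at once.

**Step 8**
Reactants: 10 hydroxy phosphono lactone
Product: 11 phosphono lactone with a C8=C9 alkene
Conditions: POCl3, pyridine, 0 °C → rt
Reagents that add atoms: none
Why: POCl3–pyridine dehydration (anti E2 elimination of the activated alcohol); the axial C8–O bond has an antiperiplanar hydrogen only at C9, H7 being syn to it, and pyridine is too weak a base to deprotonate C11.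

**Step 9**
Reactants: 11 alkene
Product: 12 8,9-cis-diol, both hydroxyls on the convex face (trans to the lactone)
Conditions: OsO4 (5 mol %), NMO, acetone–H2O, rt
Reagents that add atoms: N-methylmorpholine N-oxide, C[N+]1([O-])CCOCC1; water, O
Why: Upjohn dihydroxylation, a suprafacial [3+2] addition of OsO4; the concave side of the alkene is flanked by C1 and by the axial C7–C11 bond, so both oxygens arrive on the convex face and set C9 (9R in the target).

**Step 10**
Reactants: 12 cis-diol
Product: 13 α-ketol (C8 ketone, convex-face C9 hydroxyl)
Conditions: IBX (1.05 equiv), DMSO, rt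
Reagents that add atoms: none
Why: IBX turns 1,2-diols into α-ketols without C–C cleavage, ligand exchange at iodine being faster for the C8 hydroxyl than for the neopentyl C9 hydroxyl beside quaternary C10, and H7 lies near the carbonyl plane, which slows enolisation towards C7 and loss of O6.

**Step 11**
Reactants: 13 α-ketol
Product: 14 C9 acetate of 13
Conditions: Ac2O, pyridine, DMAP (cat.), CH2Cl2, 0 °C
Reagents that add atoms: acetic anhydride, CC(=O)OC(C)=O
Why: DMAP-catalysed acetylation of the only free hydroxyl, with retention at C9 and under conditions too mild to enolise the ketone.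

**Step 12**
Reactants: 14 acetoxy ketone
Product: 15 C8 alcohol, hydroxyl on the concave face (cis to C11, trans to the acetate)
Conditions: NaBH4, CeCl3·7H2O, MeOH–THF, −78 °C
Reagents that add atoms: none
Why: Luche-type borohydride reduction; the small hydride adds axially on the convex face, anti to the axial C7–C11 bond, so O8 becomes equatorial, cis to C11 and trans to the acetate (8R in the target), while CeCl3 and low temperature hold back acetyl migration and β-elimination.

**Step 13**
Reactants: 15 hydroxy acetate
Product: 16 C8 methacrylate of 15
Conditions: methacrylic anhydride, Et3N, DMAP, BHT (trace), CH2Cl2, 0 °C → rt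
Reagents that add atoms: methacrylic anhydride, C=C(C)C(=O)OC(=O)C(C)=C
Why: DMAP-catalysed acyl transfer from the anhydride to the single free, equatorial hydroxyl, with retention at C8.

**Step 14**
Reactants: 16 phosphono lactone diester
Product: 17 fully functionalised tricycle with the α-methylene lactone
Conditions: aq. HCHO (37 %), K2CO3, THF, 0 °C
Reagents that add atoms: formaldehyde, C=O
Why: Horner–Wadsworth–Emmons olefination of formaldehyde by the α-phosphono lactone, which needs only carbonate base, erases the undefined C11 centre and leaves the three esters intact.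

**Step 15**
Reactants: 17 tricycle
Product: 18 4,5-deoxy derivative of the target (ten-membered diene: C4=C5 ring-trans, C1=C10 ring-cis with the ester trans to C2)
Conditions: o-dichlorobenzene (dilute, degassed), BHT, 180 °C
Reagents that add atoms: none
Why: Thermal cycloreversion of the bicyclo[2.2.0]hexane through a cyclohexane-1,4-diyl, known for tricyclo[4.4.0.0(2,5)]decanes; homolysis of C1–C4 is followed by cleavage of the weakest flanking bond C5–C10 (fully substituted at C10 and next to the ester), and the chair diyl with C6 and the ester equatorial and only C9 axial gives the ring-trans C4=C5 and ring-cis C1=C10 alkenes, the enoate conjugation disfavouring onward Cope contraction.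

**Step 16**
Reactants: 18 diene
Product: 19 target
Conditions: mCPBA, CH2Cl2, 0 °C
Reagents that add atoms: mCPBA, O=C(OO)c1cccc(Cl)c1
Why: Prilezhaev epoxidation, chemoselective for the only electron-rich alkene; allylic 1,3-strain with C15 holds H6 in the alkene plane, the ring covers the face on the C7 side, and peripheral attack on the O6 side gives the 4R,5R trans-oxirane.

**Compound list**
1 | methylenecyclobutane | C=C1CCC1 | starting material
2 | 1-methylcyclobutene | CC1=CCC1 | intermediate
3 | methyl 3-oxocyclohex-1-ene-1-carboxylate | COC(=O)C1=CC(=O)CCC1 | starting material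
4 | methyl (1R,2R,5S,6R)-5-methyl-7-oxotricyclo[4.4.0.0(2,5)]decane-1-carboxylate, cis-anti-cis | COC(=O)[C@@]12CCCC(=O)[C@@H]1[C@@]3(C)CC[C@@H]23 | intermediate
5 | C7=C8 enone of 4 | COC(=O)[C@@]12CC=CC(=O)[C@@H]1[C@@]3(C)CC[C@@H]23 | intermediate
6 | 6S allylic alcohol, O6 concave | COC(=O)[C@@]12CC=C[C@H](O)[C@@H]1[C@@]3(C)CC[C@@H]23 | intermediate
7 | diethylphosphonoacetic acid | CCOP(=O)(CC(=O)O)OCC | starting material
8 | C6 diethylphosphonoacetate of 6 | COC(=O)[C@@]12CC=C[C@H](OC(=O)CP(=O)(OCC)OCC)[C@@H]1[C@@]3(C)CC[C@@H]23 | intermediate
9 | convex-face 7,8-epoxide of 8 | COC(=O)[C@@]12C[C@H]5O[C@H]5[C@H](OC(=O)CP(=O)(OCC)OCC)[C@@H]1[C@@]3(C)CC[C@@H]23 | intermediate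
10 | cis-6,12-lactone, C11 phosphonate (C11 epimers, left undefined), convex C8–OH | COC(=O)[C@@]12C[C@@H](O)[C@H]4[C@H](OC(=O)C4P(=O)(OCC)OCC)[C@@H]1[C@@]3(C)CC[C@@H]23 | intermediate
11 | phosphono lactone, C8=C9 alkene | COC(=O)[C@@]12C=C[C@H]4[C@H](OC(=O)C4P(=O)(OCC)OCC)[C@@H]1[C@@]3(C)CC[C@@H]23 | intermediate
12 | convex-face 8,9-cis-diol | COC(=O)[C@@]12[C@@H](O)[C@@H](O)[C@H]4[C@H](OC(=O)C4P(=O)(OCC)OCC)[C@@H]1[C@@]3(C)CC[C@@H]23 | intermediate
13 | C8 ketone, C9 hydroxyl | COC(=O)[C@@]12[C@@H](O)C(=O)[C@H]4[C@H](OC(=O)C4P(=O)(OCC)OCC)[C@@H]1[C@@]3(C)CC[C@@H]23 | intermediate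
14 | C8 ketone, C9 acetate | COC(=O)[C@@]12[C@@H](OC(C)=O)C(=O)[C@H]4[C@H](OC(=O)C4P(=O)(OCC)OCC)[C@@H]1[C@@]3(C)CC[C@@H]23 | intermediate
15 | concave C8–OH, C9 acetate | COC(=O)[C@@]12[C@@H](OC(C)=O)[C@H](O)[C@H]4[C@H](OC(=O)C4P(=O)(OCC)OCC)[C@@H]1[C@@]3(C)CC[C@@H]23 | intermediate
16 | C8 methacrylate, C9 acetate, C11 phosphonate | COC(=O)[C@@]12[C@@H](OC(C)=O)[C@H](OC(=O)C(C)=C)[C@H]4[C@H](OC(=O)C4P(=O)(OCC)OCC)[C@@H]1[C@@]3(C)CC[C@@H]23 | intermediate
17 | α-methylene lactone tricycle | COC(=O)[C@@]12[C@@H](OC(C)=O)[C@H](OC(=O)C(C)=C)[C@H]4[C@H](OC(=O)C4=C)[C@@H]1[C@@]3(C)CC[C@@H]23 | intermediate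
18 | 4,5-deoxy derivative of the target | C=C(C)C(=O)O[C@@H]1[C@@H]2C(=C)C(=O)O[C@@H]2/C=C(\C)CC/C=C(/C(=O)OC)[C@H]1OC(C)=O | intermediate
19 | target | C=C(C)C(=O)O[C@@H]1[C@@H]2C(=C)C(=O)O[C@@H]2[C@H]2O[C@]2(C)CC/C=C(/C(=O)OC)[C@H]1OC(C)=O | target

**Step count**
Total steps: 16.
Longest linear sequence: 16 (1 → 2 → 4 → … → 19); 15 from 3.

**Steps most likely to fail**

Step 2. What may go wrong:
- Loss of enantiofacial control, through excitation of unbound 3 or through binding of the Lewis acid at the ester carbonyl.
- Acid-induced oligomerisation of 2.

The fallback sets out from 2 and 3 and uses known chemistry only. Irradiation without any Lewis acid (350 nm, CH2Cl2, −40 °C) is the classical enone–cyclobutene photocycloaddition. It forms the same bonds and gives 4 as a racemate, that is, together with the mirror-image photoadduct F1. IBX as in step 3 carries the pair on to 5 and the mirror-image enone F2. A Corey–Bakshi–Shibata reduction (Me-CBS oxazaborolidine, BH3·SMe2, THF, −40 °C), stopped near half conversion, then serves as a kinetic resolution. With the catalyst antipode whose preferred hydride trajectory coincides with the convex face of 5, 5 should be reduced quickly. In F2 catalyst and substrate preferences oppose each other, so F2 stays behind and is removed by chromatography. The route is rejoined at 6.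

Step 15. What may go wrong:
- Partition of the 1,4-diyl between its two chairs, which exchanges the cis and trans alkene positions.
- Cleavage of C2–C3 in place of C5–C10.
- Onward Cope contraction to a divinylcyclohexane.
- Radical polymerisation of the acrylate units at high temperature.

The fallback sets out from 16 and reverses the order of ring opening and methylenation. 16, which lacks the exocyclic methylene lactone, is heated in dilute o-dichlorobenzene with BHT, or passed through a heated flow tube with short contact time, to give the cyclodecadiene phosphonate F3. Its polar phosphonate handle should ease separation from geometric or ring-contracted isomers. The Horner–Wadsworth–Emmons reaction with aqueous HCHO and K2CO3 is then run on the ten-membered ring, and the route is rejoined at 18.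

Step 7. What may go wrong:
- Sluggish attack of the stabilised carbanion on the hindered oxirane.
- Base-induced isomerisation of the oxirane to an allylic alcohol.
- Attack of the freed C8 hydroxyl on the C14 ester, which lies 1,3-cis to it.

The fallback sets out from 8 and replaces the anionic closure by an oxidative radical cyclisation (Mn(OAc)3·2H2O, Cu(OAc)2, AcOH, 60 °C). The C11 radical adds 5-exo to C7 on the side of its tether, which again makes C7–C11 cis to O6. Cu(OAc)2 then oxidises the C8 radical to the less substituted C8=C9 alkene. No C8 hydroxyl is ever formed, steps 6 to 8 drop out, and the route is rejoined at 11.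

**Further compounds**
F1 | step 2 | methyl (1S,2S,5R,6S)-5-methyl-7-oxotricyclo[4.4.0.0(2,5)]decane-1-carboxylate (mirror-image photoadduct) | COC(=O)[C@]12CCCC(=O)[C@H]1[C@]3(C)CC[C@H]23
F2 | step 2 | methyl (1S,2S,5R,6S)-5-methyl-7-oxotricyclo[4.4.0.0(2,5)]dec-8-ene-1-carboxylate (mirror-image enone) | COC(=O)[C@]12CC=CC(=O)[C@H]1[C@]3(C)CC[C@H]23
F3 | step 15 | cyclodecadiene phosphonate (18 with H and P(O)(OEt)2 on C11 in place of the methylene, C11 epimers) | C=C(C)C(=O)O[C@@H]1[C@@H]2C(P(=O)(OCC)OCC)C(=O)O[C@@H]2/C=C(\C)CC/C=C(/C(=O)OC)[C@H]1OC(C)=O
F0 | step 7 | none | none
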